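## The problem

Cladiellane numbering is used. C1 and C10 are the ring-fusion CH groups, C2 and C9 the ether carbons, C3 the lactone carbinol carbon, C6 the OMe carbon and C7 the free tertiary carbinol. C11 carries the acetate, C14 the side chain, C15 is CH(CH3) and C16 is the lactone C=O. C17 to C20 are the methyl groups on C15, C3, C7 and C11.

- The target has four rings. Ring A is a cyclohexane (C1, C10–C14), ring B a tetrahydrofuran (C1, C2, O, C9, C10), ring C an oxonane (O, C2–C9) and ring D an ε-lactone (C1–C3, O, C16, C15, C14).
- Rings B and C together are an ether-bridged ten-membered carbocycle C1–C10. This medium ring resists end-to-end closure and is the main hurdle.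
- Eight of the ten stereocentres form one contiguous block (C15, C14, C1, C2, C3 and C9, C10, C11). The pair C6/C7 lies across the medium ring, where nothing on ring A can control it.
- Three fully substituted carbinol carbons must end up in three different states: C3 as lactone oxygen, C7 as free OH, C11 as acetate.
- Late intermediates contain a tertiary acetate, a lactone with an epimerisable C15, and β-oxygenated carbonyl arrays prone to elimination or retro-aldol cleavage.
- The feature that opens the plan is that the twenty skeletal carbons are two p-menthane units. One is ring A with C20 and C15–C17.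
- A bond drawn from C4 to C9 across the ten-membered ring gives the second unit: a six-membered ring E (C4–C9) with C19 on C7 and an isopropenyl group C3(C18)=C2 on C4. The two units are joined only by C1–C2 and C9–C10.
- The sequence C9(=O)–C10–C1–C2–C3=C4 is the δ,ε-unsaturated ketone retron of an oxy-Cope rearrangement.

## Retrosynthesis

**Tertiary alcohols.** Target 26 is traced to silyl ether 25 and alcohol 24. No skeletal bond is cut. C7–OH stays masked from the fragment stage, so C11–OH is the only free hydroxyl when the acetate is put on. The forward steps are one acylation and one desilylation.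

**C3–O bond of ring D.** Cutting it gives alkenoic acid 23, with a C3=C4 alkene and a free C16 acid. A cut at the acyl C16–O bond would need a preformed C3 carbinol of defined configuration. With the C3–O cut, the side chain on C14 can reach only the face of C3 turned towards ring A, so the tether fixes C3. The forward reaction is a Markovnikov hydroacyloxylation.

**C2–O bond of ring B.** This cut leads through hemiketal 22 and allylic alcohol 20 to hydroxy acid 19 and ketone 15. C2 is the ring CH2 at the more substituted end of the C3=C4 alkene, the position that selenium dioxide oxidises. C9 can be set from C11–OH by directed reduction. C2 is then fixed by the bridge, because only the cis-bridged ether can exist. The C9–O cut was rejected because a cation at C9 lies opposite C4 and invites transannular C–C bond formation.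

**Key disconnection.** In ketone 15 the C1–C2 bond is cut and C4–C9 is reconnected, giving divinyl carbinol 13. The 6–10 bicycle becomes two six-membered rings joined by one bond. C6 and C7 now sit on a cyclohexane, where they are easy to set. A latent C2–C7 bond would give a cadinane-type decalin with a quaternary methyl/vinyl carbon and no terpene precursor. The forward reaction must form C1–C2 anti to the C14 substituent, give H1/H10 cis, and leave an alkene at C3=C4.

**C9–C10 bond.** Cutting it splits 13 into vinyllithium 12 and ketone 7. This is the only bond between the two halves, so their relative configuration follows from using enantiopure fragments and needs no induction. The axial C7 methyl of 7 must steer the nucleophile into the equatorial position.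

**Fragments.** Both 7 and hydrazone 11 go back to (R)-carvone 1.
- In 7 the carvone carbonyl carbon becomes C6, the enone alkene C7=C8, the γ-CH2 C9, and the stereocentre C4.
- In 11 the carbonyl carbon becomes C10, the methyl-bearing alkene carbon C11, and the stereocentre C14.

## Roads not taken

Alternative 1: The most obvious route cuts C6=C7 by ring-closing metathesis and ring A by an intramolecular Diels–Alder reaction (bonds C1–C10 and C13–C14). An acyclic diene ether is closed with the second-generation Grubbs catalyst to the (Z)-oxonene. This is elaborated to tetraene A1, which cyclises to rings A and B. C2, C3 and C9 must first be set one by one in an acyclic ether, which makes a long linear run-up. The Z-alkene demands an anti dioxygenation in which methanol would have to attack the secondary C6 of a trisubstituted epoxide. Ring A arrives without the C11 oxygen and with the side chain one carbon short. The chosen plan brings C6, C7, C11 and C14 in from two short fragment syntheses.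

Alternative 2: Ring C is cut at C6–C7 on a preformed hydroisobenzofuran. Iodo aldehyde A2 would be closed with CrCl2/NiCl2 (Nozaki–Hiyama–Kishi reaction). The closure is plausible, but it gives a C6 allylic alcohol next to an exocyclic methylene, so C7 still needs several redox steps. The hydroisobenzofuran with both side arms is itself a long linear target, and the C6/C7 pair is again left to medium-ring substrate control.

Alternative 3: Rings B and C are made together by a [2,3]-shift of an oxonium ylide. Tetrahydropyranyl diazoketone A3 is treated with Cu(hfacac)2, and the six-membered ether expands by three atoms. This is a true ring expansion, but it places ring A last. The furanone must be turned into a diene, combined with a dienophile of uncertain endo/exo selectivity, corrected at C14, and homologated to the propionate side chain. The C6=C7 geometry also depends on the catalyst. The chosen plan builds the same medium ring while uniting two complete halves.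

Key step: step 11

Assumption: the carbinol configurations at C10 in 9 and at C2 in 20 are destroyed in the following steps and are left open in the SMILES.

## Route

Step 1
Reactants: 1 (R)-(−)-carvone, (5R)-2-methyl-5-(prop-1-en-2-yl)cyclohex-2-en-1-one
Product: 2 (−)-cis-carveol, (1R,5R)-2-methyl-5-(prop-1-en-2-yl)cyclohex-2-en-1-ol
Conditions: NaBH4, CeCl3·7H2O, MeOH, 0 °C
Reagents that add atoms: none
Why: Luche 1,2-reduction; axial hydride delivery to the half-chair with an equatorial isopropenyl group gives the alcohol cis to that group, which sets C6 relative to C4.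

Step 2
Reactants: 2 (−)-cis-carveol
Product: 3 cis-carveyl methyl ether, (4R,6R)-6-methoxy-1-methyl-4-(prop-1-en-2-yl)cyclohex-1-ene
Conditions: NaH, MeI, THF, 0 °C to rt
Reagents that add atoms: iodomethane, CI
Why: Williamson etherification of the only hydroxyl group installs the C6 methyl ether before any other oxygen is present, so no selective methylation is needed later.

Step 3
Reactants: 3 cis-carveyl methyl ether
Product: 4 (4R,6R)-4-methoxy-3-methyl-6-(prop-1-en-2-yl)cyclohex-2-en-1-one (C9 ketone, C7=C8 alkene)
Conditions: CrO3, 3,5-dimethylpyrazole, CH2Cl2, −20 °C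
Reagents that add atoms: chromium trioxide, O=[Cr](=O)=O
Why: Allylic oxidation with the CrO3–dimethylpyrazole complex converts the ring CH2 next to the CH end of the trisubstituted alkene (C9) into the enone carbonyl; the non-basic medium leaves C4 and C6 untouched.

Step 4
Reactants: 4 enone
Product: 6 (2R,4R,5R)-5-hydroxy-4-methoxy-5-methyl-2-(prop-1-en-2-yl)cyclohexan-1-one, via pinacol boronate 5 (not isolated)
Conditions: CuCl (cat.), Xantphos (cat.), NaOtBu (cat.), B2pin2, MeOH, THF, rt; then NaBO3·4H2O, THF–H2O, rt
Reagents that add atoms: bis(pinacolato)diboron (boron of 5), CC1(C)OB(OC1(C)C)B1OC(C)(C)C(C)(C)O1; sodium perborate (oxygen of 6), [Na+].[Na+].O[B-]1(O)OO[B-](O)(O)OO1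
Why: Copper-catalysed conjugate borylation of a β-methyl enone adds boron to C7 anti to the neighbouring C6 methoxy group, and oxidation with retention gives the tertiary C7 alcohol trans to OMe; the unactivated isopropenyl group does not react.

Step 5
Reactants: 6 β-hydroxy ketone
Product: 7 (2R,4R,5R)-5-(tert-butyldimethylsilyloxy)-4-methoxy-5-methyl-2-(prop-1-en-2-yl)cyclohexan-1-one
Conditions: TBSOTf, 2,6-lutidine, CH2Cl2, −78 to 0 °C
Reagents that add atoms: tert-butyldimethylsilyl triflate, CC(C)(C)[Si](C)(C)OS(=O)(=O)C(F)(F)F
Why: Silylation of a tertiary alcohol with the silyl triflate and a weak hindered base avoids E1cB loss of the β-oxygen and epimerisation at C4; the group masks C7–OH until the last step.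

Step 6
Reactants: 1 (R)-(−)-carvone
Product: 8 (1R,4R,6R)-1-methyl-4-(prop-1-en-2-yl)-7-oxabicyclo[4.1.0]heptan-2-one
Conditions: H2O2 (aq), NaOH (cat.), MeOH, 0 °C
Reagents that add atoms: hydrogen peroxide, OO
Why: Weitz–Scheffer epoxidation attacks only the enone alkene and occurs trans to the isopropenyl group, which places the C11 oxygen trans to the C14 substituent.

Step 7
Reactants: 8 carvone oxide
Product: 9 (1R,4R)-1-methyl-4-(prop-1-en-2-yl)cyclohexane-1,2-diol (tertiary OH trans to isopropenyl, secondary carbinol open)
Conditions: LiAlH4, THF, 0 °C to rt; aqueous work-up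
Reagents that add atoms: none
Why: Hydride reduces the ketone and opens the epoxide at its less substituted carbon C12, so the oxygen stays on C11 with its configuration unchanged.

Step 8
Reactants: 9 diol
Product: 10 (2R,5R)-2-hydroxy-2-methyl-5-(prop-1-en-2-yl)cyclohexan-1-one
Conditions: SO3·pyridine, DMSO, Et3N, CH2Cl2, 0 °C
Reagents that add atoms: none
Why: Parikh–Doering oxidation takes the secondary alcohol to the C10 ketone without glycol cleavage; the tertiary alcohol cannot react.

Step 9
Reactants: 10 hydroxy ketone
Product: 11 2,4,6-triisopropylbenzenesulfonylhydrazone of 10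
Conditions: 2,4,6-iPr3C6H2SO2NHNH2, HCl (cat.), MeCN, rt
Reagents that add atoms: 2,4,6-triisopropylbenzenesulfonohydrazide, CC(C)c1cc(C(C)C)c(S(=O)(=O)NN)c(C(C)C)c1
Why: Acid-catalysed hydrazone condensation; the trisyl group blocks ortho-lithiation and loses sulfinate readily in the next step.

Step 10
Reactants: 11 trisylhydrazone; 7 silyloxy ketone
Product: 13 divinyl carbinol (ring E chair: C9 with axial OH and equatorial bond to C10, C4 equatorial isopropenyl, C6 OMe, C7 axial CH3 and OTBS; ring A: C10=C1, C11(CH3)(OH), C14 isopropenyl), via dilithio cyclohexenolate 12 (not isolated)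
Conditions: n-BuLi (3.3 equiv), THF, −78 to 0 °C; then 7, −78 °C; H2O
Reagents that add atoms: n-butyllithium (lithium of 12), [Li]CCCC
Why: Shapiro reaction; the only α-hydrogens are on C1, so the vinyllithium forms at C10, and the C11 oxygen as an alkoxide cannot leave. Its 1,2-addition to 7 comes in equatorially because the axial C7 methyl blocks the axial path, which places the two alkenyl groups trans-diequatorial.

Step 11
Reactants: 13 divinyl carbinol
Product: 15 ten-membered ketone fused to ring A (C9 ketone, (3E)-C3=C4, H1 and H10 cis, C2 trans to C15, C6 OMe, C7 OTBS, C11 OH, C14 isopropenyl), via dipotassium enolate 14 (not isolated)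
Conditions: KH, 18-crown-6, THF, 0 °C to rt; then AcOH, THF, −78 °C
Reagents that add atoms: potassium hydride (potassium of 14), [K+].[H-]
Why: KH/18-crown-6 turns both tertiary alcohols into naked potassium alkoxides, and the C9 alkoxide weakens the adjacent C4–C9 bond so that the 1,5-diene C1=C10–C9–C4–C3=C2 undergoes an anionic oxy-Cope [3,3] shift. The closest known reaction type is the ring expansion of 1-cycloalkenyl-2-alkenylcycloalkanols to fused (E)-cyclodec-5-enones. No ring is closed end to end: the ten-membered ring C1–C10 arises by four-atom expansion of ring E, C1–C2 forming as C4–C9 breaks, and ring A becomes fused at C1–C10. With both alkenyl groups equatorial on the chair of ring E only the chair transition state is within reach, which gives the E C3=C4 alkene and passes the configuration of C9/C4 on to C1. That same face of C1=C10 is the one anti to the C14 isopropenyl group, so the two carvone-derived halves are matched. C10 is set by cold protonation of enolate 14 from its outer face, opposite to the new C1–C2 bond, which makes H1 and H10 cis. The step needs this array to react alone: the C14 isopropenyl group stands only in a 1,4-relation to C1=C10 and cannot take part, and C6 and C7 are spectators. The C11 oxygen is carried as an alkoxide, a non-leaving group, so enolate 14 cannot lose it by β-elimination.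

Step 12
Reactants: 15 ten-membered ketone
Product: 17 primary alcohol (C14 side chain CH(CH3)CH2OH, C15 as in the target), via B-alkyl-9-BBN adduct 16 (not isolated)
Conditions: 9-BBN, THF, 0 °C to rt; then NaBO3·4H2O, H2O, rt
Reagents that add atoms: 9-borabicyclo[3.3.1]nonane (boron unit of 16), B1C2CCCC1CCC2; sodium perborate (oxygen of 17), [Na+].[Na+].O[B-]1(O)OO[B-](O)(O)OO1
Why: Hydroboration–oxidation; 9-BBN picks the 1,1-disubstituted alkene over the hindered trisubstituted one and the hindered ketone. In the rotamer with H14 eclipsing the C=CH2 bond it attacks from the C13 side, away from the substituted C1, which sets C15.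

Step 13
Reactants: 17 primary alcohol
Product: 18 keto acid (C16 carboxylic acid)
Conditions: TEMPO (cat.), PhI(OAc)2, MeCN–H2O, rt
Reagents that add atoms: water, O
Why: Oxoammonium oxidation of the only primary alcohol to the acid; tertiary alcohols, the alkene and the silyl ether are inert, and the near-neutral medium spares the β-hydroxy ketone.

Step 14
Reactants: 18 keto acid
Product: 19 hydroxy acid (C9–OH with the configuration of the target ether carbon)
Conditions: Me4NBH(OAc)3, MeCN–AcOH, −30 °C
Reagents that add atoms: none
Why: Evans–Saksena hydroxyl-directed reduction; boron bound to the C11 oxygen delivers hydride through a chair with C8 equatorial, so H9 enters from the C11–O side and the anti 1,3-diol with the required C9 results.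

Step 15
Reactants: 19 hydroxy acid
Product: 20 allylic alcohol (C2–OH, either epimer; C3=C4 retained)
Conditions: SeO2 (cat.), t-BuOOH, CH2Cl2, 0 °C to rt
Reagents that add atoms: tert-butyl hydroperoxide, CC(C)(C)OO
Why: Selenium dioxide allylic hydroxylation (ene reaction, then [2,3]-shift) attacks the more substituted end of the alkene, prefers CH2 over CH3 and the group cis to the vinylic hydrogen; all three rules point to C2.

Step 16
Reactants: 20 allylic alcohol
Product: 22 bridged hemiketal (C2 bearing OH and the oxygen of C9; ring B closed), via hydroxy enone 21 (not isolated)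
Conditions: MnO2, CH2Cl2, rt
Reagents that add atoms: none
Why: MnO2 oxidises only the allylic alcohol, which erases the open C2 centre; the C9 hydroxyl then adds across the ring to the C2 carbonyl as a five-membered hemiketal.

Step 17
Reactants: 22 bridged hemiketal
Product: 23 ether-bridged alkenoic acid (rings A, B and C complete, C3=C4 alkene, free C16 acid)
Conditions: Et3SiH, BF3·OEt2, CH2Cl2, −78 °C
Reagents that add atoms: none
Why: Ionic reduction of a hemiketal through an allyl-stabilised oxocarbenium ion, which takes hydride at the oxygen-bearing carbon as in Ferrier-type reactions. Only attack from the face opposite to the C3–C8 bridge keeps the bicycle cis-bridged, which sets C2.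

Step 18
Reactants: 23 alkenoic acid
Product: 24 tetracyclic lactone alcohol (ring D closed, C11–OH free, C7–OTBS)
Conditions: [N,N′-bis(3,5-di-tert-butylsalicylidene)-1,2-cyclohexanediaminato]cobalt (cat.), N-fluoro-2,4,6-trimethylpyridinium triflate, PhSiH3, PhCF3, rt
Reagents that add atoms: none
Why: Cobalt-catalysed hydrogen-atom-transfer hydroacyloxylation; hydrogen adds to C4, and the tertiary C3 centre is oxidised and captured by the tethered acid. The acid reaches only the face of C3 turned to ring A, so either alkene geometry gives the single C3 configuration.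

Step 19
Reactants: 24 lactone alcohol
Product: 25 C11 acetate, C7 silyl ether
Conditions: Ac2O, DMAP, Et3N, CH2Cl2, 40 °C
Reagents that add atoms: acetic anhydride, CC(=O)OC(C)=O
Why: DMAP-catalysed acylation of the only free hydroxyl group, an equatorial tertiary alcohol on ring A.

Step 20
Reactants: 25 acetate silyl ether
Product: 26 target CNP0238771.1
Conditions: HF·pyridine, THF, 0 °C to rt
Reagents that add atoms: none
Why: Fluoride-driven cleavage of the tertiary silyl ether under mildly acidic conditions, which leave the tertiary acetate, the lactone and C15 untouched.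

## Compound list

1 | (R)-(−)-carvone | O=C1C[C@H](C(C)=C)CC=C1C | starting material
2 | (−)-cis-carveol | O[C@@H]1C[C@H](C(C)=C)CC=C1C | intermediate
3 | cis-carveyl methyl ether | CO[C@@H]1C[C@H](C(C)=C)CC=C1C | intermediate
4 | (4R,6R)-4-methoxy-3-methyl-6-(prop-1-en-2-yl)cyclohex-2-en-1-one | CO[C@@H]1C[C@H](C(C)=C)C(=O)C=C1C | intermediate
5 | C7 pinacol boronate (boron trans to OMe) | CO[C@@H]1C[C@H](C(C)=C)C(=O)C[C@@]1(C)B2OC(C)(C)C(C)(C)O2 | intermediate
6 | (2R,4R,5R)-5-hydroxy-4-methoxy-5-methyl-2-(prop-1-en-2-yl)cyclohexan-1-one | CO[C@@H]1C[C@H](C(C)=C)C(=O)C[C@@]1(C)O | intermediate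
7 | tert-butyldimethylsilyl ether of 6 | CO[C@@H]1C[C@H](C(C)=C)C(=O)C[C@@]1(C)O[Si](C)(C)C(C)(C)C | intermediate
8 | (1R,4R,6R)-carvone oxide | O=C1C[C@H](C(C)=C)C[C@H]2O[C@@]12C | intermediate
9 | (1R,4R)-1-methyl-4-(prop-1-en-2-yl)cyclohexane-1,2-diol | OC1C[C@H](C(C)=C)CC[C@@]1(C)O | intermediate
10 | (2R,5R)-2-hydroxy-2-methyl-5-(prop-1-en-2-yl)cyclohexan-1-one | O=C1C[C@H](C(C)=C)CC[C@@]1(C)O | intermediate
11 | trisylhydrazone of 10 | CC(C)c1cc(C(C)C)c(S(=O)(=O)N/N=C2\C[C@H](C(C)=C)CC[C@@]2(C)O)c(C(C)C)c1 | intermediate
12 | dilithio cyclohexenolate (C10–Li, C11–OLi) | [Li]C1=C[C@H](C(C)=C)CC[C@@]1(C)O[Li] | intermediate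
13 | divinyl carbinol | CO[C@@H]1C[C@H](C(C)=C)[C@](O)(C[C@@]1(C)O[Si](C)(C)C(C)(C)C)C2=C[C@H](C(C)=C)CC[C@@]2(C)O | intermediate
14 | dipotassium enolate alkoxide | CO[C@@H]1C/C=C(C)/C[C@H]2[C@@H](CC[C@@](C)([O-])/C2=C(/[O-])C[C@@]1(C)O[Si](C)(C)C(C)(C)C)C(C)=C.[K+].[K+] | intermediate
15 | ten-membered ketone fused to ring A | CO[C@@H]1C/C=C(C)/C[C@H]2[C@@H](CC[C@@](C)(O)[C@H]2C(=O)C[C@@]1(C)O[Si](C)(C)C(C)(C)C)C(C)=C | intermediate
16 | B-alkyl-9-BBN adduct | CO[C@@H]1C/C=C(C)/C[C@H]2[C@@H](CC[C@@](C)(O)[C@H]2C(=O)C[C@@]1(C)O[Si](C)(C)C(C)(C)C)[C@@H](C)CB3C4CCCC3CCC4 | intermediate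
17 | C16 primary alcohol | CO[C@@H]1C/C=C(C)/C[C@H]2[C@@H](CC[C@@](C)(O)[C@H]2C(=O)C[C@@]1(C)O[Si](C)(C)C(C)(C)C)[C@@H](C)CO | intermediate
18 | C9 keto C16 acid | CO[C@@H]1C/C=C(C)/C[C@H]2[C@@H](CC[C@@](C)(O)[C@H]2C(=O)C[C@@]1(C)O[Si](C)(C)C(C)(C)C)[C@@H](C)C(=O)O | intermediate
19 | C9 hydroxy acid | CO[C@@H]1C/C=C(C)/C[C@H]2[C@@H](CC[C@@](C)(O)[C@H]2[C@@H](O)C[C@@]1(C)O[Si](C)(C)C(C)(C)C)[C@@H](C)C(=O)O | intermediate
20 | C2 allylic alcohol | CO[C@@H]1C/C=C(C)/C(O)[C@H]2[C@@H](CC[C@@](C)(O)[C@H]2[C@@H](O)C[C@@]1(C)O[Si](C)(C)C(C)(C)C)[C@@H](C)C(=O)O | intermediate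
21 | C9 hydroxy C2 enone | CO[C@@H]1C/C=C(C)/C(=O)[C@H]2[C@@H](CC[C@@](C)(O)[C@H]2[C@@H](O)C[C@@]1(C)O[Si](C)(C)C(C)(C)C)[C@@H](C)C(=O)O | intermediate
22 | bridged C2 hemiketal | CO[C@@H]1C/C=C(C)/[C@@]2(O)O[C@@H](C[C@@]1(C)O[Si](C)(C)C(C)(C)C)[C@H]3[C@@H]2[C@@H](CC[C@@]3(C)O)[C@@H](C)C(=O)O | intermediate
23 | ether-bridged alkenoic acid | CO[C@@H]1C/C=C(C)/[C@H]2O[C@@H](C[C@@]1(C)O[Si](C)(C)C(C)(C)C)[C@H]3[C@@H]2[C@@H](CC[C@@]3(C)O)[C@@H](C)C(=O)O | intermediate
24 | tetracyclic lactone, C11–OH, C7–OTBS | CO[C@@H]1CC[C@]2(C)OC(=O)[C@H](C)[C@@H]3CC[C@@](C)(O)[C@@H]4[C@H]3[C@@H]2O[C@H]4C[C@@]1(C)O[Si](C)(C)C(C)(C)C | intermediate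
25 | C11 acetate, C7–OTBS | CO[C@@H]1CC[C@]2(C)OC(=O)[C@H](C)[C@@H]3CC[C@@](C)(OC(C)=O)[C@@H]4[C@H]3[C@@H]2O[C@H]4C[C@@]1(C)O[Si](C)(C)C(C)(C)C | intermediate
26 | CNP0238771.1 | CO[C@@H]1CC[C@]2(C)OC(=O)[C@H](C)[C@@H]3CC[C@@](C)(OC(C)=O)[C@@H]4[C@H]3[C@@H]2O[C@H]4C[C@@]1(C)O | target

## Step count and least certain steps

Total: 20 steps. Longest linear sequence: 16 steps (steps 1–5 and 10–20).

**Step 11 (key step).**
- *What may go wrong:* The dialkoxide may aggregate and react slowly, so that reversal of the 1,2-addition competes. A boat transition state would erode the transfer of configuration to C1. Warm or basic quenching could bring retro-aldol opening of the β-alkoxide ketone or poor facial selectivity in the protonation at C10.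
- *Fallback:* It sets out from 13 and runs the rearrangement on a neutral species. Both tertiary alcohols are silylated with TMSOTf/2,6-lutidine to the bis(trimethylsilyl) ether F1. This is heated in o-dichlorobenzene, and a thermal siloxy-Cope shift gives the silyl enol ether F2. Mild acid methanolysis removes both trimethylsilyl groups and returns to 15.

**Step 15.**
- *What may go wrong:* Site selectivity between C2, C18 and C5 may be poor in the crowded medium ring. Overoxidation and slow turnover are also possible.
- *Fallback:* It sets out from 19 and uses a Schenck ene reaction (O2, tetraphenylporphyrin, light). This gives the transposed allylic hydroperoxide F3 (oxygen on C4, alkene C2=C3). PPh3 reduces it in the same flask to the allylic alcohol F4. Re2O7 then equilibrates the allylic system through its perrhenate esters and lets the C9 hydroxyl close on C2, coming back at 23. Steps 16 and 17 are bypassed.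

**Step 17.**
- *What may go wrong:* The strain of an E-alkene next to the bridgehead may disfavour the bridged oxocarbenium ion. Hydride may then be delivered to the vinylogous position C4, or the tertiary silyl ether or C11 hydroxyl may ionise first.
- *Fallback:* It sets out from 20 and avoids the ketone oxidation level altogether. Catalytic Re2O7 ionises only the allylic C2 alcohol of either configuration. The C9 hydroxyl traps the allyl cation, and only the cis-bridged ether can form, which leads directly to 23.

**Step 18.**
- *What may go wrong:* Hydrogen-atom transfer to a hindered trisubstituted allylic-ether alkene may be slow. Seven-membered ring closure may lose out to simple reduction, proton loss, or a 1,2-hydride shift from C2.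
- *Fallback:* It sets out from 23 and separates the two events. Mukaiyama hydration (Mn(dpm)3, PhSiH3, O2, then P(OEt)3) attacks the outward face of C3 and gives the tertiary alcohol F5. Yamaguchi lactonisation (2,4,6-trichlorobenzoyl chloride, Et3N, DMAP) closes ring D and returns to 24. A C3 epimer cannot lactonise and would be removed at this point.

**Step 3.**
- *What may go wrong:* Oxidation may compete at the C6–H bond next to the ether oxygen and at the allylic positions of the isopropenyl group.
- *Fallback:* It sets out from 3 and moves the oxygen by stepwise transposition.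
  - mCPBA epoxidises the more electron-rich ring alkene to the epoxide F6.
  - PhSeNa, made from (PhSe)2 and NaBH4, opens it at C8 to the hydroxy selenide F7.
  - H2O2 triggers selenoxide elimination towards C9 to give the tertiary allylic alcohol F8.
  - Pyridinium chlorochromate, C5H5NH[CrO3Cl], effects the oxidative 1,3-transposition to enone 4.

## Further compounds

F1 | step 11 | bis(trimethylsilyl) ether of 13 | CO[C@@H]1C[C@H](C(C)=C)[C@](O[Si](C)(C)C)(C[C@@]1(C)O[Si](C)(C)C(C)(C)C)C2=C[C@H](C(C)=C)CC[C@@]2(C)O[Si](C)(C)C
F2 | step 11 | C9 trimethylsilyl enol ether, C11 trimethylsilyl ether of 15 | CO[C@@H]1C/C=C(C)/C[C@H]2[C@@H](CC[C@@](C)(O[Si](C)(C)C)/C2=C(/O[Si](C)(C)C)C[C@@]1(C)O[Si](C)(C)C(C)(C)C)C(C)=C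
F3 | step 15 | C4 allylic hydroperoxide with C2=C3 alkene | CO[C@@H]1CC(OO)C(C)=C[C@H]2[C@@H](CC[C@@](C)(O)[C@H]2[C@@H](O)C[C@@]1(C)O[Si](C)(C)C(C)(C)C)[C@@H](C)C(=O)O
F4 | step 15 | C4 allylic alcohol with C2=C3 alkene | CO[C@@H]1CC(O)C(C)=C[C@H]2[C@@H](CC[C@@](C)(O)[C@H]2[C@@H](O)C[C@@]1(C)O[Si](C)(C)C(C)(C)C)[C@@H](C)C(=O)O
F0 | step 17 | none | none
F5 | step 18 | C3 tertiary alcohol C16 acid | CO[C@@H]1CC[C@](C)(O)[C@H]2O[C@@H](C[C@@]1(C)O[Si](C)(C)C(C)(C)C)[C@H]3[C@@H]2[C@@H](CC[C@@]3(C)O)[C@@H](C)C(=O)O
F6 | step 3 | C7–C8 epoxide of 3 | CO[C@@H]1C[C@H](C(C)=C)CC2OC12C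
F7 | step 3 | C8 phenylselanyl C7 alcohol | CO[C@@H]1C[C@H](C(C)=C)CC([Se]c2ccccc2)C1(C)O
F8 | step 3 | C7 tertiary allylic alcohol with C8=C9 alkene | CO[C@@H]1C[C@H](C(C)=C)C=CC1(C)O
A1 | alternative 1 | (Z)-oxonene tetraene for the intramolecular Diels–Alder reaction | C[C@]1(O[Si](CC)(CC)CC)CC/C=C(C)\C[C@@H](/C=C(C)/C=C)O[C@H]1/C=C/C(C)=O
A2 | alternative 2 | hydroisobenzofuran vinyl iodide aldehyde | C=C(I)C[C@@H]1O[C@H]([C@](C)(CCC=O)O[Si](CC)(CC)CC)[C@@H]2[C@H]1C(C)=CC[C@H]2C(C)=C
A3 | alternative 3 | tetrahydropyranyl diazoketone | C=C(C)[C@@H]1CC[C@](C)(O[Si](C)(C)C(C)(C)C)[C@H](CC(=O)C=[N+]=[N-])O1
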